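**Retrosynthetic overview**
1. Target ⇐ Si–O cleavage of its 9‑O‑TBS ether ⇐ ester C–O bond between O3 of the core and the trienoic acid, made in the same flask as the reductive opening of a 3α,4α‑epoxide (sets C4–H).
2. Epoxy enone ⇐ aldol/dehydration with acetone at C7 ⇐ 9α‑silyloxy‑3α,4α‑epoxy ketone ⇐ one peracid charge on a Δ8 silyl enol ether/Δ3 alkene (C9–O and C3–O bonds together).
3. Silyl enol ether ⇐ Birch reduction/O‑silylation (trans ring fusion) of a Δ3,Δ9‑dien‑8‑one ⇐ Wittig methylenation and alkene isomerisation of (S)‑Wieland–Miescher ketone.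
4. Acid ⇐ vinylogous Horner–Wadsworth–Emmons reaction of (E)‑non‑3‑en‑2‑one with triethyl 4‑phosphonocrotonate, then saponification.
5. Rings: both carbocycles (A and B) are bought intact in the Wieland–Miescher ketone; no carbocycle is built, only a transient oxirane (made in step 6, opened in step 9).

Assumption: (S)‑(+)‑Wieland–Miescher ketone is bought as such (it is also one pot from 2‑methylcyclohexane‑1,3‑dione, methyl vinyl ketone and L‑proline); locants follow eremophilane numbering (C14 = methyl on C5, C15 = methyl on C4, C11–C13 = side chain on C7), β = the face of the C5 methyl, α = the other face, and C14 and C15 are β throughout.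

**Step 1**
Reactants: 1 (E)-non-3-en-2-one; 2 triethyl 4-phosphonocrotonate [ethyl (E)-4-(diethoxyphosphoryl)but-2-enoate]
Product: 4 ethyl (2E,4E,6E)-5-methyldodeca-2,4,6-trienoate, via lithiated phosphonate 3 (not isolated)
Conditions: 2, LiHMDS, THF, −78 °C; then 1, −78 → 0 °C; I2 (2 mol%), PhH, rt; SiO2/AgNO3
Reagents that add atoms: none
Why: vinylogous Horner–Wadsworth–Emmons olefination — the phosphonate anion adds to the methyl ketone through the carbon next to phosphorus, the 2E bond of the reagent is kept, the new trisubstituted 4,5‑alkene forms mainly E, and iodine equilibrates the 4Z remainder to the more stable all‑E triene (no stereocentre formed).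

**Step 2**
Reactants: 4 ethyl (2E,4E,6E)-5-methyldodeca-2,4,6-trienoate
Product: 5 (2E,4E,6E)-5-methyldodeca-2,4,6-trienoic acid
Conditions: LiOH·H2O, THF/MeOH/H2O, rt; then 1 M HCl
Reagents that add atoms: lithium hydroxide, [Li+].[OH-]
Why: ester saponification (BAc2) at room temperature, which does not isomerise or deconjugate the triene.

**Step 3**
Reactants: 6 (S)-(+)-Wieland–Miescher ketone
Product: 7 (4aR)-4a-methyl-5-methylidene-4,4a,5,6,7,8-hexahydronaphthalen-2(3H)-one
Conditions: Ph3PCH3Br (2.5 equiv), KOt‑Bu (2.4 equiv), THF, 0 °C → rt; aq. NH4Cl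
Reagents that add atoms: methyltriphenylphosphonium bromide, C[P+](c1ccccc1)(c1ccccc1)c1ccccc1.[Br-]
Why: Wittig methylenation that is chemoselective for the saturated C4 ketone, the more electrophilic carbonyl (the C8 carbonyl is a vinylogous, enolisable enone carbonyl that the ylide does not olefinate), and that leaves the quaternary C5 centre untouched.

**Step 4**
Reactants: 7 (4aR)-4a-methyl-5-methylidene-4,4a,5,6,7,8-hexahydronaphthalen-2(3H)-one
Product: 8 (4aR)-4a,5-dimethyl-4,4a,7,8-tetrahydronaphthalen-2(3H)-one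
Conditions: RhCl3·3H2O (5 mol%), EtOH, 80 °C
Reagents that add atoms: none
Why: rhodium‑hydride alkene isomerisation (addition/β‑hydride elimination) moves the exocyclic double bond to the only ring position that carries hydrogen (C3), giving the more stable trisubstituted Δ3 alkene without cationic intermediates that could shift the C5 methyl; no stereocentre is formed.

**Step 5**
Reactants: 8 (4aR)-4a,5-dimethyl-4,4a,7,8-tetrahydronaphthalen-2(3H)-one
Product: 10 tert-butyl{[(4aS,8aS)-4a,5-dimethyl-3,4,4a,7,8,8a-hexahydronaphthalen-2-yl]oxy}dimethylsilane (trans-fused Δ8 silyl enol ether), via lithium enolate 9 (not isolated)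
Conditions: Li (2.2 equiv), t‑BuOH (1.0 equiv), NH3/THF, −78 °C; evaporate NH3; TBSCl, DMPU, THF, −78 → 0 °C
Reagents that add atoms: tert-butyldimethylsilyl chloride, CC(C)(C)[Si](C)(C)Cl
Why: dissolving‑metal (Birch‑type) conjugate reduction of the enone — C10 is protonated axially on the face opposite the C5 methyl, which gives the trans ring fusion (10α‑H), and the regiodefined Δ8 lithium enolate is trapped on oxygen while the isolated Δ3 alkene is not reduced.

**Step 6**
Reactants: 10 trans-fused Δ8 silyl enol ether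
Product: 12 9α-(tert-butyldimethylsilyloxy)-3α,4α-epoxy-10αH-11,12,13-trinoreremophilan-8-one, via silyloxy bis-epoxide 11 (not isolated)
Conditions: mCPBA (2.3 equiv), NaHCO3, CH2Cl2, −20 → 0 °C
Reagents that add atoms: meta-chloroperoxybenzoic acid (mCPBA), OOC(=O)c1cccc(Cl)c1
Why: Rubottom oxidation and Prilezhaev epoxidation by one peracid charge — both π bonds are attacked on the α face, away from the axial C5 methyl, the silyloxy‑oxirane opens with O8 → O9 silyl shift to the equatorial 9α‑silyloxy ketone, and the 3α,4α‑oxirane fixes the C3–O bond.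

**Step 7**
Reactants: 12 9α-(tert-butyldimethylsilyloxy)-3α,4α-epoxy-10αH-11,12,13-trinoreremophilan-8-one
Product: 14 9α-(tert-butyldimethylsilyloxy)-3α,4α-epoxy-11-hydroxy-7βH,10αH-eremophilan-8-one, via lithium enolate 13 (not isolated)
Conditions: LDA (1.1 equiv), THF, −78 °C; acetone (5 equiv), −78 °C, 10 min; AcOH, −78 °C
Reagents that add atoms: acetone, CC(C)=O
Why: kinetic LDA deprotonation takes the unhindered C7–H2 and not the tertiary silyloxy‑bearing C9–H, and the lithium enolate adds to acetone (aldol addition; the equatorial C7 centre is erased in step 8), the oxirane being inert to LDA at −78 °C.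

**Step 8**
Reactants: 14 9α-(tert-butyldimethylsilyloxy)-3α,4α-epoxy-11-hydroxy-7βH,10αH-eremophilan-8-one
Product: 16 9α-(tert-butyldimethylsilyloxy)-3α,4α-epoxy-10αH-eremophil-7(11)-en-8-one, via tertiary mesylate 15 (not isolated)
Conditions: MsCl, Et3N, CH2Cl2, 0 °C; then DBU, rt
Reagents that add atoms: none
Why: mesylation of the tertiary aldol hydroxyl (through sulfene) and E1cB elimination through the C8 enolate put the double bond in conjugation as the C7=C11 isopropylidene, removing the C7 stereocentre and leaving the oxirane alone.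

**Step 9**
Reactants: 16 9α-(tert-butyldimethylsilyloxy)-3α,4α-epoxy-10αH-eremophil-7(11)-en-8-one; 5 (2E,4E,6E)-5-methyldodeca-2,4,6-trienoic acid
Product: 19 9α-(tert-butyldimethylsilyloxy)-8-oxo-4αH,10αH-eremophil-7(11)-en-3α-yl (2E,4E,6E)-5-methyldodeca-2,4,6-trienoate, via mixed anhydride 17 (not isolated), via titanium alkoxide 18 (not isolated)
Conditions: flask A: 16, Cp2TiCl (2.2 equiv), 1,4‑cyclohexadiene (10 equiv), THF, rt; flask B: 5, 2,4,6‑Cl3C6H2COCl, Et3N, THF, rt (gives 17); then B into A, DMAP, rt; aq. HCl work‑up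
Reagents that add atoms: none
Why: Proposed new method: reductive epoxide opening with acylative capture — Cp2Ti(III)Cl homolyses the C4–O bond to the tertiary C4 radical while O3 stays on titanium and C3 is untouched, 1,4‑cyclohexadiene delivers H to C4 axially on the α face (anti to the axial C5 methyl, so C15 ends equatorial, β), and the Cp2Ti(IV)(Cl) alkoxide 18 is then acylated on O3 by the DMAP‑activated mixed anhydride 17 (Ti–O to acyl–O exchange driven by the titanium carboxylate), so the ester forms without isolating the free alcohol; the closest known reactions are the Nugent–RajanBabu reductive epoxide opening, the cleavage of titanocene alkoxides by Me3SiCl in catalytic titanocene protocols and the Yamaguchi esterification.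

**Step 10**
Reactants: 19 9α-(tert-butyldimethylsilyloxy)-8-oxo-4αH,10αH-eremophil-7(11)-en-3α-yl (2E,4E,6E)-5-methyldodeca-2,4,6-trienoate
Product: 20 (3R,4R,5R,9S,10R)-9-hydroxy-8-oxoeremophil-7(11)-en-3-yl (2E,4E,6E)-5-methyldodeca-2,4,6-trienoate (CNP0211657.1)
Conditions: HF·pyridine, pyridine/THF, 0 °C → rt
Reagents that add atoms: none
Why: fluoride‑driven Si–O cleavage (silyl ether deprotection) under buffered, weakly acidic conditions that do not trigger α‑ketol rearrangement, C9 epimerisation or triene isomerisation.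

**Compound list**
1 | (E)-non-3-en-2-one | CCCCC/C=C/C(C)=O | starting material
2 | triethyl 4-phosphonocrotonate [ethyl (E)-4-(diethoxyphosphoryl)but-2-enoate] | CCOC(=O)/C=C/CP(=O)(OCC)OCC | starting material
3 | lithiated phosphonate (4-lithio derivative of 2) | CCOC(=O)/C=C/C([Li])P(=O)(OCC)OCC | intermediate (not isolated)
4 | ethyl (2E,4E,6E)-5-methyldodeca-2,4,6-trienoate | CCCCC/C=C/C(C)=C/C=C/C(=O)OCC | intermediate
5 | (2E,4E,6E)-5-methyldodeca-2,4,6-trienoic acid | CCCCC/C=C/C(C)=C/C=C/C(=O)O | intermediate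
6 | (S)-(+)-Wieland–Miescher ketone [(8aS)-8a-methyl-3,4,8,8a-tetrahydronaphthalene-1,6(2H,7H)-dione] | O=C1CCCC2=CC(=O)CC[C@]12C | starting material
7 | (4aR)-4a-methyl-5-methylidene-4,4a,5,6,7,8-hexahydronaphthalen-2(3H)-one | C=C1CCCC2=CC(=O)CC[C@]12C | intermediate
8 | (4aR)-4a,5-dimethyl-4,4a,7,8-tetrahydronaphthalen-2(3H)-one | CC1=CCCC2=CC(=O)CC[C@]12C | intermediate
9 | lithium enolate: lithium (4aS,8aS)-4a,5-dimethyl-3,4,4a,7,8,8a-hexahydronaphthalen-2-olate (trans-fused, 10α-H) | CC1=CCC[C@H]2C=C(O[Li])CC[C@]12C | intermediate (not isolated)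
10 | tert-butyl{[(4aS,8aS)-4a,5-dimethyl-3,4,4a,7,8,8a-hexahydronaphthalen-2-yl]oxy}dimethylsilane (trans-fused Δ8 silyl enol ether) | CC1=CCC[C@H]2C=C(O[Si](C)(C)C(C)(C)C)CC[C@]12C | intermediate
11 | silyloxy bis-epoxide: 8β-(tert-butyldimethylsilyloxy)-3α,4α:8α,9α-diepoxy-10αH-11,12,13-trinoreremophilane | O1[C@@H]2CC[C@H]3[C@@H]4O[C@]4(O[Si](C)(C)C(C)(C)C)CC[C@]3(C)[C@]12C | intermediate (not isolated)
12 | 9α-(tert-butyldimethylsilyloxy)-3α,4α-epoxy-10αH-11,12,13-trinoreremophilan-8-one | O1[C@@H]2CC[C@H]3[C@H](O[Si](C)(C)C(C)(C)C)C(=O)CC[C@]3(C)[C@]12C | intermediate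
13 | lithium enolate: lithium Δ7-enolate of 12 | O1[C@@H]2CC[C@H]3[C@H](O[Si](C)(C)C(C)(C)C)C(O[Li])=CC[C@]3(C)[C@]12C | intermediate (not isolated)
14 | 9α-(tert-butyldimethylsilyloxy)-3α,4α-epoxy-11-hydroxy-7βH,10αH-eremophilan-8-one | O1[C@@H]2CC[C@H]3[C@H](O[Si](C)(C)C(C)(C)C)C(=O)[C@H](C(C)(C)O)C[C@]3(C)[C@]12C | intermediate
15 | tertiary mesylate: 11-methanesulfonate of 14 | O1[C@@H]2CC[C@H]3[C@H](O[Si](C)(C)C(C)(C)C)C(=O)[C@H](C(C)(C)OS(C)(=O)=O)C[C@]3(C)[C@]12C | intermediate (not isolated)
16 | 9α-(tert-butyldimethylsilyloxy)-3α,4α-epoxy-10αH-eremophil-7(11)-en-8-one | O1[C@@H]2CC[C@H]3[C@H](O[Si](C)(C)C(C)(C)C)C(=O)C(=C(C)C)C[C@]3(C)[C@]12C | intermediate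
17 | mixed anhydride: (2E,4E,6E)-5-methyldodeca-2,4,6-trienoic 2,4,6-trichlorobenzoic anhydride | CCCCC/C=C/C(C)=C/C=C/C(=O)OC(=O)c1c(Cl)cc(Cl)cc1Cl | intermediate (not isolated)
18 | titanium alkoxide: chlorobis(cyclopentadienyl)titanium(IV) 3α-alkoxide of 9α-(tert-butyldimethylsilyloxy)-3α-hydroxy-4αH,10αH-eremophil-7(11)-en-8-one | Cl[Ti](C1C=CC=C1)(C1C=CC=C1)O[C@@H]1CC[C@H]2[C@H](O[Si](C)(C)C(C)(C)C)C(=O)C(=C(C)C)C[C@]2(C)[C@H]1C | intermediate (not isolated)
19 | 9α-(tert-butyldimethylsilyloxy)-8-oxo-4αH,10αH-eremophil-7(11)-en-3α-yl (2E,4E,6E)-5-methyldodeca-2,4,6-trienoate | CCCCC/C=C/C(C)=C/C=C/C(=O)O[C@@H]1CC[C@H]2[C@H](O[Si](C)(C)C(C)(C)C)C(=O)C(=C(C)C)C[C@]2(C)[C@H]1C | intermediate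
20 | (3R,4R,5R,9S,10R)-9-hydroxy-8-oxoeremophil-7(11)-en-3-yl (2E,4E,6E)-5-methyldodeca-2,4,6-trienoate (CNP0211657.1) | CCCCC/C=C/C(C)=C/C=C/C(=O)O[C@@H]1CC[C@H]2[C@H](O)C(=O)C(=C(C)C)C[C@]2(C)[C@H]1C | target

**Step count**
Total: 10 steps. Longest linear sequence: 8 steps (6 → 20, steps 3–10); the acid branch is 2 steps (1 + 2 → 5) and joins at step 9.

**Three steps most likely to fail**

Step 9 (the proposed new step). The risks are hydrogen delivery to the wrong face of C4, attack of Ti(III) on the enone, and slow acylation of the titanium alkoxide. The fallback sets out from 16 and comes back at 19, using only known reactions. Treating 16 with Cp2TiCl in THF without a hydrogen donor gives the known Ti(III) epoxide-to-allylic-alcohol isomerisation and yields 9α-(tert-butyldimethylsilyloxy)-3α-hydroxy-10αH-eremophila-4(15),7(11)-dien-8-one F1. Hydroxyl-directed hydrogenation of the exocyclic alkene with Crabtree's catalyst (H2, CH2Cl2) adds hydrogen from the α face and gives 9α-(tert-butyldimethylsilyloxy)-3α-hydroxy-4αH,10αH-eremophil-7(11)-en-8-one F2. Ordinary Yamaguchi esterification of F2 with 5 (through 17, DMAP, toluene) then gives 19. This costs two more steps but removes both unknowns of step 9.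

Step 1. The ketone olefination can give a poor 4E/4Z ratio or conjugate addition. The fallback sets out from 1 and comes back at 4, building the chain two carbons at a time. Reaction of 1 with triethyl phosphonoacetate (NaH, THF) gives ethyl (2E,4E)-3-methyldeca-2,4-dienoate F3, whose minor 2Z isomer is removed at this simple stage. DIBAL‑H reduction gives (2E,4E)-3-methyldeca-2,4-dien-1-ol F4, and MnO2 oxidation gives (2E,4E)-3-methyldeca-2,4-dienal F5. A second Horner–Wadsworth–Emmons reaction of this aldehyde with triethyl phosphonoacetate (LiCl, DBU, MeCN) is reliably E‑selective and gives 4.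

Step 7. Acetone can quench the enolate by proton transfer, and the tertiary aldolate can revert. The fallback sets out from 12 and comes back at 16, bypassing 14. Palladium-catalysed α‑alkenylation of the C7 enolate of 12 with 2‑bromopropene (LiHMDS, Pd2(dba)3, t‑Bu3P·HBF4, toluene, 50 °C) gives 9α-(tert-butyldimethylsilyloxy)-3α,4α-epoxy-7βH,10αH-eremophil-11-en-8-one F6. DBU in CH2Cl2 then moves the isopropenyl double bond into conjugation and gives 16.

**Further compounds**
F1 | step 9 | 9α-(tert-butyldimethylsilyloxy)-3α-hydroxy-10αH-eremophila-4(15),7(11)-dien-8-one | O[C@@H]1CC[C@H]2[C@H](O[Si](C)(C)C(C)(C)C)C(=O)C(=C(C)C)C[C@]2(C)C1=C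
F2 | step 9 | 9α-(tert-butyldimethylsilyloxy)-3α-hydroxy-4αH,10αH-eremophil-7(11)-en-8-one | O[C@@H]1CC[C@H]2[C@H](O[Si](C)(C)C(C)(C)C)C(=O)C(=C(C)C)C[C@]2(C)[C@H]1C
F3 | step 1 | ethyl (2E,4E)-3-methyldeca-2,4-dienoate | CCCCC/C=C/C(C)=C/C(=O)OCC
F4 | step 1 | (2E,4E)-3-methyldeca-2,4-dien-1-ol | CCCCC/C=C/C(C)=C/CO
F5 | step 1 | (2E,4E)-3-methyldeca-2,4-dienal | CCCCC/C=C/C(C)=C/C=O
F6 | step 7 | 9α-(tert-butyldimethylsilyloxy)-3α,4α-epoxy-7βH,10αH-eremophil-11-en-8-one | O1[C@@H]2CC[C@H]3[C@H](O[Si](C)(C)C(C)(C)C)C(=O)[C@H](C(C)=C)C[C@]3(C)[C@]12C
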